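Eremophilane numbering is used: ring A is the cyclohexanone C1–C2(=O)–C3–C4(Me)–C5(Me)–C10, ring B is C5–C6–C7–C8–C9–C10. The route rests on excising C3, the methylene lying between the carbonyl C2 and the more substituted, stereogenic C4 of ring A: what remains is a cis-hydrindan-2-one (C1, C2, C4, C5, C10) that is the methylated Pauson–Khand adduct of an acyclic 1,7-enyne. The key step, a one-pot β-oxido carbenoid ring enlargement with dibromomethyllithium, re-inserts C3 between C2 and C4 with retention at C4, converting the cyclopentanone into ring A and completing the fully configured cis-decalin core in one operation.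

Key step: step 9

Remark: in this numbering C7 carries the isopropenyl group, C8 and C9 carry the ester oxygens and C10 is the ring-fusion CH; the target is (4S,5R,7R,8R,9S,10S). The configuration at the carbinol carbon of 17 and 18 (and at C4 of F2) is not defined and has no consequence for the route.

Step 1
Reactants: 1 (R)-4-benzyloxazolidin-2-one; 2 3-methylbut-2-enoyl chloride
Product: 4 (R)-4-benzyl-3-(3-methylbut-2-enoyl)oxazolidin-2-one, via lithium oxazolidinide 3 (not isolated)
Conditions: n-BuLi, THF, −78 °C; then 2, −78 → 0 °C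
Reagents that add atoms: none
Why: N-acylation of the lithiated Evans auxiliary with an acid chloride is standard imide formation and creates no stereocentre.

Step 2
Reactants: 4 (R)-4-benzyl-3-(3-methylbut-2-enoyl)oxazolidin-2-one; 5 1-bromobut-2-yne
Product: 7 (R)-4-benzyl-3-[(2R)-2-(prop-1-en-2-yl)hex-4-ynoyl]oxazolidin-2-one, via sodium dienolate 6 (not isolated)
Conditions: NaHMDS, THF, −78 °C; then 5, −78 → −40 °C
Reagents that add atoms: none
Why: Evans-type deconjugative α-alkylation: γ-deprotonation of the s-cis enoyl imide gives the chelated (Z)-dienolate, which the propargylic bromide should attack at the α-carbon on the face opposite the benzyl group, setting C7 as (R).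

Step 3
Reactants: 7 (R)-4-benzyl-3-[(2R)-2-(prop-1-en-2-yl)hex-4-ynoyl]oxazolidin-2-one
Product: 8 (2R)-2-(prop-1-en-2-yl)hex-4-yn-1-ol
Conditions: LiBH4, MeOH (1 equiv), Et2O, 0 °C
Reagents that add atoms: none
Why: Reductive cleavage of the imide by LiBH4 attacks the exocyclic carbonyl and releases the auxiliary without enolising the α-stereocentre.

Step 4
Reactants: 8 (2R)-2-(prop-1-en-2-yl)hex-4-yn-1-ol
Product: 9 (2R)-2-(prop-1-en-2-yl)hex-4-ynal
Conditions: Dess–Martin periodinane, NaHCO3, CH2Cl2, 0 °C → rt; used at once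
Reagents that add atoms: none
Why: Buffered Dess–Martin oxidation is neutral and non-enolising, so the α-stereocentre and the β,γ-double bond should stay in place.

Step 5
Reactants: 9 (2R)-2-(prop-1-en-2-yl)hex-4-ynal
Product: 11 (3S,4R,5R)-5-(prop-1-en-2-yl)non-1-en-7-yne-3,4-diol, via silylated borinate adduct 10 (not isolated)
Conditions: CH2=CHCH2SiMe2N(i-Pr)2, n-BuLi, TMEDA, Et2O, 0 °C; (−)-Ipc2BOMe, −78 °C; BF3·OEt2; then 9, −78 °C; then H2O2, KF, KHCO3, THF/MeOH, rt
Reagents that add atoms: allyl(diisopropylamino)dimethylsilane C=CC[Si](C)(C)N(C(C)C)C(C)C; hydrogen peroxide OO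
Why: Brown-type allylboration with an (E)-γ-silylallyl diisopinocampheylborane goes through a closed chair transition state, so the E geometry should give the anti adduct and the isopinocampheyl groups (from (+)-α-pinene) should select the aldehyde face that sets C8 as (R), after which Tamao–Fleming oxidation of the C–Si bond with retention sets C9 as (S).

Step 6
Reactants: 11 (3S,4R,5R)-5-(prop-1-en-2-yl)non-1-en-7-yne-3,4-diol
Product: 12 (4R,5S)-2,2-dimethyl-4-[(3R)-2-methylhept-1-en-5-yn-3-yl]-5-vinyl-1,3-dioxolane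
Conditions: 2,2-dimethoxypropane, PPTS (cat.), CH2Cl2, rt
Reagents that add atoms: 2,2-dimethoxypropane COC(C)(C)OC
Why: Acid-catalysed transacetalisation gives the cis-dioxolane, which protects both hydroxyls and holds the alkene and alkyne arms cis for the next step.

Step 7
Reactants: 12 (4R,5S)-2,2-dimethyl-4-[(3R)-2-methylhept-1-en-5-yn-3-yl]-5-vinyl-1,3-dioxolane
Product: 14 (3aS,4S,5R,6R)-4,5-(isopropylidenedioxy)-1-methyl-6-(prop-1-en-2-yl)-3,3a,4,5,6,7-hexahydro-2H-inden-2-one, via hexacarbonyldicobalt alkyne complex 13 (not isolated)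
Conditions: Co2(CO)8, CH2Cl2, rt; then NMO, CH2Cl2, 0 °C → rt
Reagents that add atoms: dicobalt octacarbonyl O=C=[Co](=C=O)(=C=O)(=C=O)[Co](=C=O)(=C=O)(=C=O)=C=O
Why: Intramolecular Pauson–Khand [2+2+1] cycloaddition of the 1,7-enyne forms ring B (C5–C10 bond) and the cyclopentenone (C1–C2 and C2–C4 bonds) with the methyl-bearing alkyne carbon α to the new carbonyl, and a chair-like tether with the isopropenyl group and the C8–O bond equatorial should set C10 with H-10 trans to the C9–O bond.

Step 8
Reactants: 14 (3aS,4S,5R,6R)-4,5-(isopropylidenedioxy)-1-methyl-6-(prop-1-en-2-yl)-3,3a,4,5,6,7-hexahydro-2H-inden-2-one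
Product: 16 (1R,3aS,4S,5R,6R,7aS)-4,5-(isopropylidenedioxy)-1,7a-dimethyl-6-(prop-1-en-2-yl)octahydro-2H-inden-2-one, via trimethylsilyl enol ether 15 (not isolated)
Conditions: MeMgBr, CuBr·SMe2 (cat.), TMSCl, HMPA, THF, −78 → −30 °C; then NaOMe, MeOH, rt
Reagents that add atoms: methylmagnesium bromide C[Mg]Br
Why: Chlorosilane-accelerated copper-catalysed conjugate addition should deliver methyl to C5 on the face of H-10, opposite the axial C9–O bond, giving the cis-fused quaternary centre, and methanolysis with base equilibration should then place the C4 methyl on the convex face, cis to the C5 methyl.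

Step 9
Reactants: 16 (1R,3aS,4S,5R,6R,7aS)-4,5-(isopropylidenedioxy)-1,7a-dimethyl-6-(prop-1-en-2-yl)octahydro-2H-inden-2-one
Product: 20 (4S,5R,7R,8R,9S,10S)-8,9-(isopropylidenedioxy)eremophil-11-en-2-one, via lithium dibromomethyl carbinolate 17 (not isolated), via β-oxido carbenoid 18 (not isolated), via lithium enolate 19 (not isolated)
Conditions: CH2Br2, LiTMP, THF, −78 °C; then n-BuLi (2 equiv), −78 → 0 °C; aq NH4Cl
Reagents that add atoms: dibromomethane BrCBr
Why: Dibromomethyllithium, generated from CH2Br2 and LiTMP in the presence of 16, adds to the C2 carbonyl to give carbinolate 17, bromine–lithium exchange with n-BuLi gives β-oxido carbenoid 18, and loss of bromide coupled to a 1,2-shift of a ring bond from C2 to the carbenoid carbon (the future C3) gives the ring-enlarged enolate 19 and, on protonation, ketone 20; the closest known type is the β-oxido carbenoid one-carbon homologation of cycloalkanones, a semipinacol (Tiffeneau–Demjanov-like) ring enlargement. Ring A is therefore not closed by a cyclisation but arises by 5→6 ring expansion, the C2–C4 bond being exchanged for C2–C3 and C3–C4. No new stereocentre is created: C4 migrates with retention, so the cis C4/C5 dimethyl relationship fixed by equilibration in 16 is carried over unchanged, C5 and C10 are untouched, and the carbinol configuration of 17 and 18 is lost on rearrangement. The step needs regioselectivity (migration of C4, not C1), which should be secured by the higher migratory aptitude of the more substituted secondary α-carbon in carbenoid rearrangements of this type; because the enolate forms specifically towards C3, C4 ends up β to the carbonyl and can no longer epimerise. Addition rather than enolisation is favoured by generating the carbenoid at −78 °C in the presence of the ketone, and the acetonide, the isopropenyl group and the ring-B stereocentres are inert to the amide base and to n-BuLi at low temperature.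

Step 10
Reactants: 20 (4S,5R,7R,8R,9S,10S)-8,9-(isopropylidenedioxy)eremophil-11-en-2-one
Product: 21 (4S,5R,7R,8R,9S,10S)-8,9-dihydroxyeremophil-11-en-2-one
Conditions: AcOH/H2O (4:1), 40 °C
Reagents that add atoms: none
Why: Mild acid hydrolysis of the acetal frees the cis-diol, and since both carbons α to the ketone are methylenes no stereocentre can epimerise.

Step 11
Reactants: 21 (4S,5R,7R,8R,9S,10S)-8,9-dihydroxyeremophil-11-en-2-one; 22 tigloyl chloride [(E)-2-methylbut-2-enoyl chloride]
Product: 24 (4S,5R,7R,8R,9S,10S)-8,9-bis(tigloyloxy)eremophil-11-en-2-one (CNP0249036.2), via C8 monotiglate 23 (not isolated)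
Conditions: 22 (3 equiv), DMAP, pyridine, CH2Cl2, 0 → 40 °C
Reagents that add atoms: second equivalent of tigloyl chloride C/C=C(\C)C(=O)Cl
Why: DMAP-catalysed acylation (nucleophilic catalysis) consumes two equivalents of tigloyl chloride, the first expected to esterify the equatorial C8 hydroxyl to give monoester 23 and the second, with excess reagent and warming, the hindered axial C9 hydroxyl, while the stable (E) geometry of the tigloyl unit is retained.

Compound list
1 | (R)-4-benzyloxazolidin-2-one | O=C1N[C@H](Cc2ccccc2)CO1 | starting material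
2 | 3-methylbut-2-enoyl chloride | CC(C)=CC(=O)Cl | starting material
3 | lithium (R)-4-benzyl-2-oxooxazolidin-3-ide | [Li+].O=C1[N-][C@H](Cc2ccccc2)CO1 | intermediate
4 | (R)-4-benzyl-3-(3-methylbut-2-enoyl)oxazolidin-2-one | CC(C)=CC(=O)N1[C@H](Cc2ccccc2)COC1=O | intermediate
5 | 1-bromobut-2-yne | CC#CCBr | starting material
6 | sodium (Z)-dienolate of 4 | [Na+].C=C(C)/C=C(\[O-])N1[C@H](Cc2ccccc2)COC1=O | intermediate
7 | (R)-4-benzyl-3-[(2R)-2-(prop-1-en-2-yl)hex-4-ynoyl]oxazolidin-2-one | C=C(C)[C@@H](CC#CC)C(=O)N1[C@H](Cc2ccccc2)COC1=O | intermediate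
8 | (2R)-2-(prop-1-en-2-yl)hex-4-yn-1-ol | C=C(C)[C@@H](CC#CC)CO | intermediate
9 | (2R)-2-(prop-1-en-2-yl)hex-4-ynal | C=C(C)[C@@H](CC#CC)C=O | intermediate
10 | diisopinocampheylborinate of the anti β-(aminosilyl) homoallylic alcohol | C=C(C)[C@@H](CC#CC)[C@@H](OB([C@H]1[C@H](C)[C@H]2C[C@@H](C1)C2(C)C)[C@H]1[C@H](C)[C@H]2C[C@@H](C1)C2(C)C)[C@@H]([Si](C)(C)N(C(C)C)C(C)C)C=C | intermediate
11 | (3S,4R,5R)-5-(prop-1-en-2-yl)non-1-en-7-yne-3,4-diol | C=C(C)[C@@H](CC#CC)[C@@H](O)[C@@H](O)C=C | intermediate
12 | (4R,5S)-2,2-dimethyl-4-[(3R)-2-methylhept-1-en-5-yn-3-yl]-5-vinyl-1,3-dioxolane | C=C(C)[C@@H](CC#CC)[C@H]1OC(C)(C)O[C@H]1C=C | intermediate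
13 | hexacarbonyldicobalt complex of the alkyne of 12 | CC12[Co]3(=C=O)(=C=O)(=C=O)[Co]1(=C=O)(=C=O)(=C=O)C23C[C@H](C(C)=C)[C@H]1OC(C)(C)O[C@H]1C=C | intermediate
14 | (3aS,4S,5R,6R)-4,5-(isopropylidenedioxy)-1-methyl-6-(prop-1-en-2-yl)-3,3a,4,5,6,7-hexahydro-2H-inden-2-one | C=C(C)[C@H]1CC2=C(C)C(=O)C[C@@H]2[C@@H]3OC(C)(C)O[C@H]13 | intermediate
15 | trimethylsilyl enol ether (C2=C4) of 16 | C=C(C)[C@H]1C[C@]2(C)C(C)=C(O[Si](C)(C)C)C[C@@H]2[C@@H]3OC(C)(C)O[C@H]13 | intermediate
16 | (1R,3aS,4S,5R,6R,7aS)-4,5-(isopropylidenedioxy)-1,7a-dimethyl-6-(prop-1-en-2-yl)octahydro-2H-inden-2-one | C=C(C)[C@H]1C[C@]2(C)[C@@H](C)C(=O)C[C@@H]2[C@@H]3OC(C)(C)O[C@H]13 | intermediate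
17 | lithium alkoxide of the C2 dibromomethyl carbinol of 16 | [Li+].C=C(C)[C@H]1C[C@]2(C)[C@@H](C)C([O-])(C(Br)Br)C[C@@H]2[C@@H]3OC(C)(C)O[C@H]13 | intermediate
18 | β-oxido carbenoid (lithium alkoxide with CH(Li)Br at C2) | [Li+].C=C(C)[C@H]1C[C@]2(C)[C@@H](C)C([O-])(C([Li])Br)C[C@@H]2[C@@H]3OC(C)(C)O[C@H]13 | intermediate
19 | lithium C2=C3 enolate of 20 | [Li+].C=C(C)[C@H]1C[C@@]2(C)[C@H](CC([O-])=C[C@@H]2C)[C@@H]3OC(C)(C)O[C@H]13 | intermediate
20 | (4S,5R,7R,8R,9S,10S)-8,9-(isopropylidenedioxy)eremophil-11-en-2-one | C=C(C)[C@H]1C[C@@]2(C)[C@H](CC(=O)C[C@@H]2C)[C@@H]3OC(C)(C)O[C@H]13 | intermediate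
21 | (4S,5R,7R,8R,9S,10S)-8,9-dihydroxyeremophil-11-en-2-one | C=C(C)[C@H]1C[C@@]2(C)[C@H](CC(=O)C[C@@H]2C)[C@H](O)[C@@H]1O | intermediate
22 | tigloyl chloride | C/C=C(\C)C(=O)Cl | starting material
23 | (4S,5R,7R,8R,9S,10S)-9-hydroxy-8-(tigloyloxy)eremophil-11-en-2-one | C=C(C)[C@H]1C[C@@]2(C)[C@H](CC(=O)C[C@@H]2C)[C@H](O)[C@@H]1OC(=O)/C(C)=C/C | intermediate
24 | (4S,5R,7R,8R,9S,10S)-8,9-bis(tigloyloxy)eremophil-11-en-2-one | C=C(C)[C@H]1C[C@@]2(C)[C@H](CC(=O)C[C@@H]2C)[C@H](OC(=O)/C(C)=C/C)[C@@H]1OC(=O)/C(C)=C/C | target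

Total step count: 11
Longest linear sequence: 11 steps (1 + 2 → 24)

Steps most likely to fail

1. Step 9. The carbenoid or the amide base may enolise the cyclopentanone instead of adding to it, and part of the rearrangement may proceed by migration of the less substituted C1, giving the regioisomeric ring enlargement. The fallback fixes the regiochemistry through the enol ether instead of migratory aptitude. It sets out from 15, isolated by a non-aqueous work-up of step 8 in place of the methanolysis, and comes back at 20. Simmons–Smith cyclopropanation (Et2Zn, CH2I2, CH2Cl2, 0 °C, carbenoid as limiting reagent so that the electron-rich enol ether reacts before the isopropenyl group) should give the siloxycyclopropane F1. Saegusa–Ito oxidative ring opening (FeCl3, DMF, 0 °C) should cleave the internal C2–C4 bond to the tertiary C4 radical and give the ring-expanded β-chloro ketone F2. Elimination (NaOAc, MeOH, reflux) should give the Δ3-enone F3. Dissolving-metal reduction (Li, NH3, THF, t-BuOH 1 equiv, −78 °C) should then protonate C4 so that its methyl becomes equatorial, cis to the C5 methyl, giving 20.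

2. Step 8. Conjugate addition to the tetrasubstituted enone may be sluggish and lose out to 1,2-addition.

3. Step 5. The β,γ-unsaturated aldehyde may lose configuration at C7 or isomerise into conjugation before it is trapped, and the reagent and the α-stereocentre may be mismatched. The fallback avoids handling the free aldehyde. It sets out from alcohol 8 and comes back at 11. Iridium-catalysed transfer-hydrogenative anti-(α-benzoyloxy)allylation of 8 with prop-2-ene-1,1-diyl dibenzoate (cyclometalated Ir–chiral bisphosphine catalyst, ligand enantiomer chosen for the 8R,9S sense, K3PO4, THF, 70 °C) generates the aldehyde only transiently and should give the anti diol monobenzoate F4. Methanolysis (K2CO3, MeOH, rt) then gives 11.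

Further compounds
F1 | step 9 | siloxycyclopropane from 15 (CH2 across C2=C4, convex face assumed) | C=C(C)[C@H]1C[C@]2(C)[C@@]4(C)C[C@@]4(O[Si](C)(C)C)C[C@@H]2[C@@H]3OC(C)(C)O[C@H]13
F2 | step 9 | 4-chloro-8,9-(isopropylidenedioxy)eremophil-11-en-2-one | C=C(C)[C@H]1C[C@@]2(C)[C@H](CC(=O)CC2(C)Cl)[C@@H]3OC(C)(C)O[C@H]13
F3 | step 9 | (5S,7R,8R,9S,10S)-8,9-(isopropylidenedioxy)eremophila-3,11-dien-2-one | C=C(C)[C@H]1C[C@@]2(C)[C@H](CC(=O)C=C2C)[C@@H]3OC(C)(C)O[C@H]13
F4 | step 5 | (3S,4R,5R)-4-hydroxy-5-(prop-1-en-2-yl)non-1-en-7-yn-3-yl benzoate | C=C(C)[C@@H](CC#CC)[C@@H](O)[C@@H](OC(=O)c1ccccc1)C=C
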